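**Strategy.** Each 3-aryl-p-menth-1-ene ring (C1 methyl, C3 aryl, C4 isopropyl) is disconnected at C1–C6 and C3–C4. The ring hides a 2-methylcyclohex-2-enone: if C2 is a ketone, C1 and C3 are its two nucleophilic α-carbons and C4–C5–C6 is an enal, electrophilic at both ends. One amine-catalysed Michael addition/aldol condensation/decarboxylation between a β-keto ester and (E)-4-methylpent-2-enal therefore closes the ring and sets C4. The precursors are two acyclic carbonyl compounds without ring or stereocentre. The C2 carbonyl is then spent in a Shapiro reaction to give (R)-α-phellandrene, two molecules of which alkylate 2',4',6'-trihydroxychalcone at C3, trans to isopropyl.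

Key step: step 1

Remark: tert-butyl 3-oxopentanoate, (E)-4-methylpent-2-enal, 2',4',6'-trihydroxychalcone and the (R)-configured silyl prolinol catalyst are taken as purchasable; the menthene numbering above (C1 methyl, C3 aryl, C4 isopropyl) is used in all explanations.

Step 1
Reactants: 1 tert-butyl 3-oxopentanoate (1.2 equiv); 2 (E)-4-methylpent-2-enal
Product: 5 (5S)-2-methyl-5-(propan-2-yl)cyclohex-2-en-1-one, via Michael adduct 3 (not isolated), via keto ester 4 (not isolated)
Conditions: (R)-2-{bis[3,5-bis(trifluoromethyl)phenyl](trimethylsilyloxy)methyl}pyrrolidine (10 mol%), neat, rt; then p-TsOH·H2O (20 mol%), toluene, 80 °C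
Reagents that add atoms: none
Why: The secondary amine condenses with 2 to an (E)-iminium ion, and the acidic methylene of 1 (later C3) adds to its β-carbon (later C4) from the face left open by the diaryl(silyloxy)methyl group, so that catalyst control alone fixes C4 as (R) in 3 and (S) in 5 (Michael addition). After acidification the ethyl ketone enolises toward its CH2 (later C1), which attacks the aldehyde carbon (later C6) in a 6-(enolexo)-exo-trig aldol closure, and dehydration delivers the C6=C1 bond as part of a conjugated enone. The tert-butyl ester then leaves as 2-methylpropene and the β-keto acid loses CO2, which erases the uncontrolled centre at C3. The closest known reaction type is the amine-catalysed Michael addition/aldol condensation/decarboxylation of tert-butyl β-keto esters with enals to chiral cyclohexenones. The step needs 1,4- over 1,2-addition, secured by iminium activation and the soft 1,3-dicarbonyl donor, and ring closure through the ethyl CH2, secured because this is the only enolisable position that can reach the aldehyde in a six-membered ring.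

Step 2
Reactants: 5 (5S)-2-methyl-5-(propan-2-yl)cyclohex-2-en-1-one
Product: 6 4-methyl-N'-[(5S)-2-methyl-5-(propan-2-yl)cyclohex-2-en-1-ylidene]benzenesulfonohydrazide
Conditions: TsNHNH2 (1.05 equiv), cat. HCl, MeOH, rt to 50 °C
Reagents that add atoms: p-toluenesulfonohydrazide, Cc1ccc(cc1)S(=O)(=O)NN
Why: Acid-catalysed condensation of the conjugated ketone to its tosylhydrazone occurs at the carbonyl group only and leaves the isopropyl-bearing centre, which carries no acidic hydrogen, untouched.

Step 3
Reactants: 6 4-methyl-N'-[(5S)-2-methyl-5-(propan-2-yl)cyclohex-2-en-1-ylidene]benzenesulfonohydrazide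
Product: 8 (5R)-2-methyl-5-(propan-2-yl)cyclohexa-1,3-diene, via alkenyllithium 7 (not isolated)
Conditions: MeLi (2.5 equiv), Et2O, 0 °C to rt; then H2O, 0 °C
Reagents that add atoms: none
Why: Shapiro reaction, in which MeLi removes the N–H and then a hydrogen of the α'-methylene (later C3), the dianion expels sulfinate and N2 to give alkenyllithium 7, and protonation leaves a new C2=C3 double bond conjugated with the unmoved C1=C6 bond while the C4 centre is not involved (its descriptor changes to R only through the priority rules).

Step 4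
Reactants: 8 (5R)-2-methyl-5-(propan-2-yl)cyclohexa-1,3-diene (2.5 equiv); 9 2',4',6'-trihydroxychalcone
Product: 11 neolinderachalcone, via monoalkylated chalcone 10 (not isolated)
Conditions: p-TsOH·H2O (20 mol%), CH2Cl2, rt
Reagents that add atoms: none
Why: Friedel–Crafts alkylation, in which protonation of the diene at C6 gives the methyl-substituted allyl cation over C1–C2–C3 and the two free ring positions of the phloroglucinol attack its secondary terminus C3 in turn, anti to the neighbouring isopropyl group, so that each new aryl-bearing centre is set (R) and trans by the existing C4 centre.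

Compound list
1 | tert-butyl 3-oxopentanoate | CCC(=O)CC(=O)OC(C)(C)C | starting material
2 | (E)-4-methylpent-2-enal | CC(C)/C=C/C=O | starting material
3 | tert-butyl (3R)-5-oxo-2-propanoyl-3-(propan-2-yl)pentanoate (epimers at C2) | CCC(=O)C(C(=O)OC(C)(C)C)[C@@H](C(C)C)CC=O | intermediate
4 | tert-butyl (6R)-3-methyl-2-oxo-6-(propan-2-yl)cyclohex-3-ene-1-carboxylate (epimers at C1) | CC1=CC[C@H](C(C)C)C(C(=O)OC(C)(C)C)C1=O | intermediate
5 | (5S)-2-methyl-5-(propan-2-yl)cyclohex-2-en-1-one, (S)-carvotanacetone | CC1=CC[C@H](C(C)C)CC1=O | intermediate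
6 | 4-methyl-N'-[(5S)-2-methyl-5-(propan-2-yl)cyclohex-2-en-1-ylidene]benzenesulfonohydrazide | CC1=CC[C@H](C(C)C)CC1=NNS(=O)(=O)c1ccc(C)cc1 | intermediate
7 | [(3R)-6-methyl-3-(propan-2-yl)cyclohexa-1,5-dien-1-yl]lithium | [Li]C1=C[C@@H](C(C)C)CC=C1C | intermediate
8 | (5R)-2-methyl-5-(propan-2-yl)cyclohexa-1,3-diene, (R)-α-phellandrene | CC1=CC[C@H](C(C)C)C=C1 | intermediate
9 | (E)-3-phenyl-1-(2,4,6-trihydroxyphenyl)prop-2-en-1-one, 2',4',6'-trihydroxychalcone | O=C(/C=C/c1ccccc1)c1c(O)cc(O)cc1O | starting material
10 | (E)-3-phenyl-1-{2,4,6-trihydroxy-3-[(1R,6R)-3-methyl-6-(propan-2-yl)cyclohex-2-en-1-yl]phenyl}prop-2-en-1-one | CC1=C[C@H](c2c(O)cc(O)c(C(=O)/C=C/c3ccccc3)c2O)[C@@H](C(C)C)CC1 | intermediate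
11 | neolinderachalcone, (E)-3-phenyl-1-{2,4,6-trihydroxy-3,5-bis[(1R,6R)-3-methyl-6-(propan-2-yl)cyclohex-2-en-1-yl]phenyl}prop-2-en-1-one | CC1=C[C@H](c2c(O)c(C(=O)/C=C/c3ccccc3)c(O)c([C@H]3C=C(C)CC[C@@H]3C(C)C)c2O)[C@@H](C(C)C)CC1 | target

Total step count: 4. Longest linear sequence: 4 steps (1 and 2 to 5, then 6, 8 and 11).

Steps most likely to fail, in order of risk:

First, step 4. The acid may close the 2'-hydroxychalcone to the flavanone, add a phenol across the ring double bond of a menthenyl group already installed, or stop after the first alkylation. The fallback sets out from 8. The same acid-mediated alkylation is run on purchased 2',4',6'-trihydroxyacetophenone, which has no enone and a more nucleophilic ring, to give 1-{2,4,6-trihydroxy-3,5-bis[(1R,6R)-3-methyl-6-(propan-2-yl)cyclohex-2-en-1-yl]phenyl}ethan-1-one F1. A Claisen–Schmidt condensation of F1 with benzaldehyde (KOH, EtOH/H2O, rt) then builds the enone last and comes back to the route at 11.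

Second, step 1. Ring closure through the hindered ethyl CH2 may be slow, so that retro-Michael reaction in the acid stage erodes the enantiomeric purity, or the β-branched enal may add sluggishly. The fallback keeps the same two ring bonds and adds the methyl group afterwards. It sets out from 2 and uses purchased tert-butyl 3-oxobutanoate under the conditions of step 1. The reaction passes through the Michael adduct tert-butyl (3R)-2-acetyl-5-oxo-3-(propan-2-yl)pentanoate F2 and the keto ester tert-butyl (6R)-2-oxo-6-(propan-2-yl)cyclohex-3-ene-1-carboxylate F3, neither isolated, to (5S)-5-(propan-2-yl)cyclohex-2-en-1-one F4. α-Iodination (I2, pyridine, CH2Cl2) gives (5S)-2-iodo-5-(propan-2-yl)cyclohex-2-en-1-one F5, and Suzuki coupling with methylboronic acid (PdCl2(dppf), K3PO4, THF/H2O, 60 °C) comes back to the route at 5.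

Third, step 3. Deprotonation at the γ-methylene instead of the α'-methylene, addition of MeLi to the C=N bond, or [1,5]-hydrogen shifts while the volatile diene is isolated may lead to isomeric dienes. The fallback sets out from 5. Kinetic deprotonation at the α'-methylene (LiN(iPr)2, THF, −78 °C) and trapping with PhNTf2 gives (3R)-6-methyl-3-(propan-2-yl)cyclohexa-1,5-dien-1-yl trifluoromethanesulfonate F6. Its palladium-catalysed formate reduction (Pd(OAc)2, PPh3, Bu3N, HCO2H, DMF, 60 °C) comes back to the route at 8.

Further compounds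
F1 | step 4 | 1-{2,4,6-trihydroxy-3,5-bis[(1R,6R)-3-methyl-6-(propan-2-yl)cyclohex-2-en-1-yl]phenyl}ethan-1-one | CC1=C[C@H](c2c(O)c(C(C)=O)c(O)c([C@H]3C=C(C)CC[C@@H]3C(C)C)c2O)[C@@H](C(C)C)CC1
F2 | step 1 | tert-butyl (3R)-2-acetyl-5-oxo-3-(propan-2-yl)pentanoate | CC(=O)C(C(=O)OC(C)(C)C)[C@@H](C(C)C)CC=O
F3 | step 1 | tert-butyl (6R)-2-oxo-6-(propan-2-yl)cyclohex-3-ene-1-carboxylate | O=C1C=CC[C@H](C(C)C)C1C(=O)OC(C)(C)C
F4 | step 1 | (5S)-5-(propan-2-yl)cyclohex-2-en-1-one | O=C1C=CC[C@H](C(C)C)C1
F5 | step 1 | (5S)-2-iodo-5-(propan-2-yl)cyclohex-2-en-1-one | O=C1C(I)=CC[C@H](C(C)C)C1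
F6 | step 3 | (3R)-6-methyl-3-(propan-2-yl)cyclohexa-1,5-dien-1-yl trifluoromethanesulfonate | CC1=CC[C@H](C(C)C)C=C1OS(=O)(=O)C(F)(F)F
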